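Retrosynthetic cuts, in order: the aryl–CHO bond, the aryl–C(O)CH2CHMe2 bond and the two O-methyl masks; then the bond from the benzylic carbon to C6 of the bornane, made at the ketone level; last the aryl–O bond to C2.
Enabling feature: the oxepine ring (O, C2, C1, C6, benzylic C, two neighbouring arene carbons) hangs on the endo valences of C2 and C6. These lie side by side beneath quaternary C1, so a formyl group ortho to an endo C2 aryl ether rests under C6 of a C5=C6 alkene.
Forward: bicycle and arene are bought. C5 of bornyl acetate is oxidised and turned into the C5=C6 alkene, the halves are joined through oxygen by SNAr, and rhodium-catalysed hydroacylation closes the seven-membered ring, the only ring that has to be made.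
The ring ketone then marks its neighbouring methoxy group for selective cleavage and is reduced to CH2. The freed phenol steers the isovaleryl group to its ortho carbon, the last aromatic CH is formylated, and the remaining methyl ether is cleaved.
Stereochemistry: C1, C2 and C4 are those of (1R,2S,4R)-(+)-borneol and no step touches them; C6 is set in the ring closure by delivery to the endo face from the C2 tether.

Key step: step 6

Remark: terpene carbons keep bornane numbers throughout (C1 = CMe bridgehead, C2 = C–O, C4 = CH bridgehead, C7 = CMe2); arene positions of the tetracycles carry primed 1-benzoxepine numbers (O1′, benzylic C5′, 6′ next to C5′, 9′ next to O1′); 2-fluoro-4,6-dimethoxybenzaldehyde is assumed to be purchasable.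

Step 1
Reactants: 1 (1R,2S,4R)-(+)-borneol
Product: 2 (1R,2S,4R)-(+)-bornyl acetate
Conditions: Ac2O, pyridine, DMAP (cat.), rt
Reagents that add atoms: acetic anhydride, CC(=O)OC(C)=O
Why: DMAP-catalysed O-acetylation (nucleophilic acyl substitution) shields the carbinol from chromium(VI) and touches no stereocentre.

Step 2
Reactants: 2 (+)-bornyl acetate
Product: 3 (1R,2S,4R)-5-oxobornyl acetate (endo-2-acetoxybornan-5-one)
Conditions: CrO3, AcOH–Ac2O, rt → 45 °C
Reagents that add atoms: chromium trioxide, O=[Cr](=O)=O
Why: Chromium(VI) oxidation of an unactivated methylene group, the classical remote oxidation of bornyl acetate, should fall mainly on C5 because C3 is deactivated by the adjacent acetoxy carbon and C6 is crowded by quaternary C1 and the endo acetate, and any 6-oxo isomer carried along would give the same alkene in step 4.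

Step 3
Reactants: 3 5-oxobornyl acetate
Product: 4 5-oxobornyl acetate N-tosylhydrazone
Conditions: TsNHNH2, EtOH, HCl (cat.), reflux
Reagents that add atoms: p-toluenesulfonohydrazide, Cc1ccc(cc1)S(=O)(=O)NN
Why: Acid-catalysed hydrazone condensation works on camphor-type ketones and leaves the ester and the stereocentres alone.

Step 4
Reactants: 4 5-oxobornyl acetate N-tosylhydrazone
Product: 6 (1R,2S,4S)-born-5-en-2-endo-ol, via dilithio bornenolate 5 (not isolated)
Conditions: MeLi (6 equiv), Et2O, 0 °C → rt; then H2O
Reagents that add atoms: none
Why: Shapiro reaction, as in the conversion of camphor into 2-bornene: the second deprotonation can only occur at C6 since C4 is a bridgehead, loss of sulfinate and nitrogen gives vinyllithium 5, which water protonates, and the excess methyllithium takes off the acetyl group by double addition.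

Step 5
Reactants: 6 born-5-en-2-endo-ol; 7 2-fluoro-4,6-dimethoxybenzaldehyde
Product: 9 2-[(1R,2S,4S)-born-5-en-2-endo-yloxy]-4,6-dimethoxybenzaldehyde, via potassium bornenolate 8 (not isolated)
Conditions: KH, THF, 0 °C → rt; then 7, 18-crown-6 (cat.), 0 → 45 °C
Reagents that add atoms: none
Why: Nucleophilic aromatic substitution by addition–elimination: the ortho formyl group stabilises the Meisenheimer adduct, both methoxy groups are meta to the carbon attacked and so do not oppose it, and the C2–O bond is not broken, which keeps the endo configuration.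

Step 6
Reactants: 9 2-(born-5-en-2-endo-yloxy)-4,6-dimethoxybenzaldehyde
Product: 10 bornane-fused 6′,8′-dimethoxy-1-benzoxepin-5′-one (O1′ on C2 endo; C5′ on C6 endo; bornane descriptors 1R,2S,4R,6R)
Conditions: [Rh(nbd)2]BF4 (10 mol %), dcpe (10 mol %), H2 then Ar purge, 1,2-dichloroethane, 60 °C
Reagents that add atoms: none
Why: Cationic rhodium(I) adds oxidatively into the formyl C–H bond of 9 while the neighbouring aryl ether oxygen holds the acyl rhodium hydride in a five-membered chelate that slows CO extrusion; the C5=C6 alkene then binds, Rh–H adds syn across it (H to C5, Rh to C6) and C–C reductive elimination joins the acyl carbon to C6. The closest known reactions are the heteroatom-chelated intramolecular alkene hydroacylations of ortho-alkenyloxy- and ortho-alkenylthiobenzaldehydes to seven- and eight-membered benzo-fused ketones, and the hydroacylation of norbornenes with ortho-oxygenated benzaldehydes. The oxepinone closes in a 7-exo-trig sense (C5 stays outside the new ring) by way of an eight-membered rhodacycle that the bound oxygen divides into two five-membered rings. C6 is the only new stereocentre and is fixed by the substrate: the tether hangs from the endo oxygen at C2 and can bring rhodium only to the endo face, the face 7,7-dimethylnorbornenes offer anyway because the syn C7 methyl group covers the exo face, and syn insertion followed by retentive reductive elimination leaves the acyl group endo. The step needs C6 over C5 and hydroacylation over decarbonylation: bonding at C5 would require a nine-membered rhodacycle stretched across the diagonal of the bicycle whereas endo C2 and endo C6 are direct neighbours under C1, and chelation together with the release of norbornene strain on insertion favours the productive path. An achiral bisphosphine suffices because no stereochemical information has to come from the catalyst.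

Step 7
Reactants: 10 bornane-fused 6′,8′-dimethoxy-1-benzoxepin-5′-one
Product: 12 bornane-fused 6′-hydroxy-8′-methoxy-1-benzoxepin-5′-one, via dichloroboron chelate 11 (not isolated)
Conditions: BCl3 (1.2 equiv), CH2Cl2, −78 → −20 °C; then H2O
Reagents that add atoms: none
Why: Chelation-controlled cleavage of an aryl methyl ether with boron trichloride: boron bridges the ketone oxygen and the peri 6′-oxygen and chloride removes that methyl group by SN2, whereas the 8′-methoxy group has no carbonyl neighbour and O1′ lies on the side of the ring turned away from the carbonyl oxygen.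

Step 8
Reactants: 12 bornane-fused 6′-hydroxy-8′-methoxy-1-benzoxepin-5′-one
Product: 14 bornane-fused 6′-hydroxy-8′-methoxy-1-benzoxepine with C5′H2 (bornane descriptors 1R,2S,4R,6S), via benzylic alcohol 13 (not isolated)
Conditions: Et3SiH (5 equiv), CF3CO2H–CH2Cl2, 0 °C → rt
Reagents that add atoms: none
Why: Ionic hydrogenation: the protonated ketone and then the benzylic cation from alcohol 13, both stabilised by three oxygen donors on the ring, accept hydride from the silane, and C6 cannot epimerise because only the endo isomer can span the seven-membered ring.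

Step 9
Reactants: 14 bornane-fused 6′-hydroxy-8′-methoxy-1-benzoxepine; 15 isovaleryl chloride
Product: 16 7′-isovaleryl-6′-hydroxy-8′-methoxy tetracycle
Conditions: TiCl4, CH2Cl2, −20 °C → rt; then H2O
Reagents that add atoms: none
Why: Friedel–Crafts acylation templated by the titanium phenoxide: the acyl group is delivered to C7′, the only free position ortho to the hydroxyl group, where the product is held as a six-membered chelate, while C9′ has no such neighbour.

Step 10
Reactants: 16 7′-isovaleryl-6′-hydroxy-8′-methoxy tetracycle
Product: 18 9′-formyl-7′-isovaleryl-6′-hydroxy-8′-methoxy tetracycle, via chloro(methoxy)methyl arene 17 (not isolated)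
Conditions: Cl2CHOMe, TiCl4, CH2Cl2, −20 → 0 °C; then H2O
Reagents that add atoms: dichloromethyl methyl ether, COC(Cl)Cl; water, O
Why: Rieche formylation: C9′ is the only aromatic CH left and is still activated by an ortho methoxy group, the ortho ring oxygen and the para hydroxyl group, and hydrolysis of 17 on work-up releases the aldehyde.

Step 11
Reactants: 18 9′-formyl-7′-isovaleryl-6′-hydroxy-8′-methoxy tetracycle
Product: 20 CNP0246493.1 (9′-formyl-6′,8′-dihydroxy-7′-isovaleryl tetracycle; bornane descriptors 1R,2S,4R,6S), via dichloroboron chelate 19 (not isolated)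
Conditions: BCl3 (3 equiv), CH2Cl2, −78 → −10 °C; then H2O
Reagents that add atoms: none
Why: Chelation-assisted demethylation: the 8′-methoxy group lies between two carbonyl groups and should lose its methyl group to chloride well below 0 °C, whereas the C2–O bond is a neopentyl-type endo bond whose rear side is closed by the C7 methyl group and whose ionisation gets no σ-assistance.

Compound list
1 | (1R,2S,4R)-(+)-borneol | C1C[C@@H]2C[C@H](O)[C@@]1(C)C2(C)C | starting material
2 | (1R,2S,4R)-(+)-bornyl acetate | C1C[C@@H]2C[C@H](OC(C)=O)[C@@]1(C)C2(C)C | intermediate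
3 | (1R,2S,4R)-5-oxobornyl acetate | C1C(=O)[C@@H]2C[C@H](OC(C)=O)[C@@]1(C)C2(C)C | intermediate
4 | 5-oxobornyl acetate N-tosylhydrazone | C1C(=NNS(=O)(=O)c3ccc(C)cc3)[C@@H]2C[C@H](OC(C)=O)[C@@]1(C)C2(C)C | intermediate
5 | dilithio bornenolate (C5-lithio-born-5-en-2-endo-ol lithium alkoxide) | C1=C([Li])[C@@H]2C[C@H](O[Li])[C@@]1(C)C2(C)C | intermediate
6 | (1R,2S,4S)-born-5-en-2-endo-ol | C1=C[C@@H]2C[C@H](O)[C@@]1(C)C2(C)C | intermediate
7 | 2-fluoro-4,6-dimethoxybenzaldehyde | COc1cc(F)c(C=O)c(OC)c1 | starting material
8 | potassium bornenolate (potassium salt of 6) | C1=C[C@@H]2C[C@H]([O-])[C@@]1(C)C2(C)C.[K+] | intermediate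
9 | 2-[(1R,2S,4S)-born-5-en-2-endo-yloxy]-4,6-dimethoxybenzaldehyde | C1=C[C@@H]3C[C@H](Oc2cc(OC)cc(OC)c2C=O)[C@@]1(C)C3(C)C | intermediate
10 | bornane-fused 6′,8′-dimethoxy-1-benzoxepin-5′-one | COc1cc2c(c(OC)c1)C(=O)[C@@H]1C[C@@H]3C[C@H](O2)[C@@]1(C)C3(C)C | intermediate
11 | 6′-O-dichloroboryl chelate of the oxepinone | COc1cc2c(c(OB(Cl)Cl)c1)C(=O)[C@@H]1C[C@@H]3C[C@H](O2)[C@@]1(C)C3(C)C | intermediate
12 | bornane-fused 6′-hydroxy-8′-methoxy-1-benzoxepin-5′-one | COc1cc2c(c(O)c1)C(=O)[C@@H]1C[C@@H]3C[C@H](O2)[C@@]1(C)C3(C)C | intermediate
13 | C5′ benzylic alcohol (carbinol configuration not defined) | COc1cc2c(c(O)c1)C(O)[C@@H]1C[C@@H]3C[C@H](O2)[C@@]1(C)C3(C)C | intermediate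
14 | bornane-fused 6′-hydroxy-8′-methoxy-1-benzoxepine (C5′H2) | COc1cc2c(c(O)c1)C[C@@H]1C[C@@H]3C[C@H](O2)[C@@]1(C)C3(C)C | intermediate
15 | isovaleryl chloride (3-methylbutanoyl chloride) | CC(C)CC(=O)Cl | starting material
16 | 7′-isovaleryl-6′-hydroxy-8′-methoxy tetracycle | CC(C)CC(=O)c1c(OC)cc2c(c1O)C[C@@H]1C[C@@H]3C[C@H](O2)[C@@]1(C)C3(C)C | intermediate
17 | 9′-[chloro(methoxy)methyl] derivative of 16 (new carbon not defined) | CC(C)CC(=O)c1c(OC)c(C(Cl)OC)c2c(c1O)C[C@@H]1C[C@@H]3C[C@H](O2)[C@@]1(C)C3(C)C | intermediate
18 | 9′-formyl-7′-isovaleryl-6′-hydroxy-8′-methoxy tetracycle | CC(C)CC(=O)c1c(OC)c(C=O)c2c(c1O)C[C@@H]1C[C@@H]3C[C@H](O2)[C@@]1(C)C3(C)C | intermediate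
19 | 8′-O-dichloroboryl chelate (drawn with the 6′-OH free) | CC(C)CC(=O)c1c(OB(Cl)Cl)c(C=O)c2c(c1O)C[C@@H]1C[C@@H]3C[C@H](O2)[C@@]1(C)C3(C)C | intermediate
20 | CNP0246493.1 | CC(C)CC(=O)c1c(O)c(C=O)c2c(c1O)C[C@@H]1C[C@@H]3C[C@H](O2)[C@@]1(C)C3(C)C | target

Total step count: 11. Longest linear sequence: 11 steps, from 1; compounds 7 and 15 are bought and enter directly.

Steps most likely to fail

Step 6. The acyl rhodium hydride may lose CO and kill the catalyst. The 6-methoxy oxygen may chelate the metal on the wrong side of the acyl group. The crowded alkene carbon next to C1 may also refuse to insert. The fallback makes the same bond with an acyl radical instead of a metal hydride, and it sets out from 9. Pinnick oxidation (NaClO2, NaH2PO4, 2-methyl-2-butene, t-BuOH–H2O) would give 2-(born-5-en-2-endo-yloxy)-4,6-dimethoxybenzoic acid F1. Treatment with (PhSe)2 and Bu3P would convert it into Se-phenyl 2-(born-5-en-2-endo-yloxy)-4,6-dimethoxybenzenecarboselenoate F2. Slow addition of Bu3SnH/AIBN in refluxing benzene would then release the aroyl radical. This radical does not decarbonylate and should add 7-exo to the endo face at C6 of the strained alkene before hydrogen abstraction at C5. The fallback rejoins the route at 10.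

Step 5. The secondary alkoxide may transfer hydride to the formyl group (Meerwein–Ponndorf/Oppenauer-type redox). Displacement may also be slow because the two methoxy groups drain the acceptor strength of the aldehyde. The fallback changes the oxidation level of the activating group and sets out from 7 and 8. Compound 7 would first be converted into 2-fluoro-4,6-dimethoxybenzonitrile F3 (I2, aq NH3, THF, rt), whose cyano group cannot accept hydride from an alkoxide. Alkoxide 8 would displace fluoride from it (THF–DMF, rt → 60 °C) to give 2-(born-5-en-2-endo-yloxy)-4,6-dimethoxybenzonitrile F4. DIBAL-H (toluene, −78 °C) followed by dilute aqueous HCl would release the aldehyde, rejoining the route at 9.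

Step 9. Attack may occur para to the hydroxyl group at C9′, O-acylation may occur without migration to carbon, or the Lewis acid may ionise the C2–O bond. The fallback builds the side chain on an ortho-specific formylation that needs no strong Lewis acid, and it sets out from 14. Casnati–Skattebøl formylation (MgCl2, Et3N, paraformaldehyde, MeCN, reflux) passes through the magnesium phenoxide and can only reach C7′. It would give the 7′-formyl-6′-hydroxy-8′-methoxy tetracycle F5. Isobutylmagnesium bromide (2.2 equiv, THF, 0 °C) would add to give the 7′-(1-hydroxy-3-methylbutyl) phenol F6. MnO2 in CH2Cl2 would oxidise this benzylic alcohol to the ketone, rejoining the route at 16.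

Further compounds
F1 | step 6 | 2-(born-5-en-2-endo-yloxy)-4,6-dimethoxybenzoic acid | C1=C[C@@H]3C[C@H](Oc2cc(OC)cc(OC)c2C(=O)O)[C@@]1(C)C3(C)C
F2 | step 6 | Se-phenyl 2-(born-5-en-2-endo-yloxy)-4,6-dimethoxybenzenecarboselenoate | C1=C[C@@H]3C[C@H](Oc2cc(OC)cc(OC)c2C(=O)[Se]c4ccccc4)[C@@]1(C)C3(C)C
F3 | step 5 | 2-fluoro-4,6-dimethoxybenzonitrile | COc1cc(F)c(C#N)c(OC)c1
F4 | step 5 | 2-(born-5-en-2-endo-yloxy)-4,6-dimethoxybenzonitrile | C1=C[C@@H]3C[C@H](Oc2cc(OC)cc(OC)c2C#N)[C@@]1(C)C3(C)C
F5 | step 9 | 7′-formyl-6′-hydroxy-8′-methoxy tetracycle | O=Cc1c(OC)cc2c(c1O)C[C@@H]1C[C@@H]3C[C@H](O2)[C@@]1(C)C3(C)C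
F6 | step 9 | 7′-(1-hydroxy-3-methylbutyl)-6′-hydroxy-8′-methoxy tetracycle (carbinol configuration not defined) | CC(C)CC(O)c1c(OC)cc2c(c1O)C[C@@H]1C[C@@H]3C[C@H](O2)[C@@]1(C)C3(C)C
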